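The readings are simulated on assumed constants, noise included.

Late in the noon run Q was falling, from 73.2% at 25.0 h to 43.0% at 60.0 h, but I reckoned first how fast a flask makes it.

common to all: J 0.82 mM (held)

| flask | E | temperature | remark | time |
|---|---|---|---|---|
| noon | 27 mM | 28 °C | run made earlier |  |
| winter | 42 mM | 44 °C | run made earlier |  |
| north | 19 mM | 50 °C |  | 20 h |
| north-west | 19 mM |  | at 50 °C until 6.0 h, from then on at 20 °C | 20 h |
| north-east | 19 mM | 35 °C |  | 20 h |
| south-west | 19 mM | 20 °C |  | 20 h |

| run | time / h | Q / % | D / % |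
|---|---|---|---|
| noon | 4.00 | 18.4 | 0 |
| noon | 8.00 | 33.6 | 1.1 |
| noon | 12.0 | 49.3 | 6.3 |
| noon | 20.0 | 72.0 | 13.1 |
| noon | 25.0 | 73.2 | 17.4 |
| noon | 40.0 | 56.8 | 29.2 |
| noon | 60.0 | 43.0 | 36.8 |
| winter | 3.00 | 9.4 | 1.4 |
| winter | 6.00 | 15.7 | 4.8 |
| winter | 8.00 | 19.6 | 5.7 |
| winter | 12.0 | 27.6 | 8.9 |
| winter | 15.0 | 29.7 | 13.0 |
| winter | 20.0 | 36.4 | 16.8 |

(readings scatter by 1 percentage point)

- the numbers in the tables scatter with a standard deviation of 1 percentage point
- at the start none of J is in solution

1. the flask with the highest share of Q in all that became Q or D or X ("all alike" if they lie within 1.5 percentage points) (north / north-west / north-east / south-west / all alike)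
2. share of Q in all that became Q or D or X, north
3. share of Q in all that became Q or D or X, north-west
4. share of Q in all that became Q or D or X, north-east
5. share of Q in all that became Q or D or X, south-west

Counted as Q plus D, the noon run turned E at 1.25 mM h⁻¹ over its first 12.0 h, and the winter run turned it at 1.33 mM h⁻¹ over its first 8.00 h. Winter held 1.56 times the E, at 44 °C rather than 28 °C, yet its rate stood a factor of 1.06 higher, so I looked past E and heat to J. Solution holds 0.82 mM of J and starts with none, so, taking one J per E, a charge of 19 mM must refill it 23.2 times. I took J's passage into solution as the rate-limiting step, as a working guess, and carried the mean of the two rates as the crossing rate, the mM of E a flask with J held at 0.82 mM turns per hour at that pace: 1.29 mM h⁻¹. The noon count then slowed to 0.996 mM h⁻¹ between 12.0 h and 20.0 h, a factor of 0.797, which may be thinning E or Q passing unseen to X. A charge of 19 mM therefore takes 14.7 h at the crossing rate and 19.1 h at the slowed one, and both fit inside 20 h. I expected E to be through by then wherever that pace held, though 20 °C lies below both runs.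

The forecast read the runs the same way, “E loss is zero-order, probably limited by J supply”, and put south-west first, with 43.5% for north, 84.5% for north-west, 73% for north-east and 90% for south-west. I backed the same flask.

The flasks gave 29.1% in north, 74.7% in north-west, 57.7% in north-east and 91.5% in south-west.

    E + G → Q, rate k1*[E]^0.5*[G] (k = 1.70 L⁰·⁵ mol⁻⁰·⁵ min⁻¹, Ea = 72.0 kJ mol⁻¹)
    Q → X (k = 2.70 × 10⁻⁴ min⁻¹, Ea = 94.0 kJ mol⁻¹)
    Q ⇌ D (K = 0.770, k = 7.10 × 10⁻⁴ min⁻¹, Ea = 97.0 kJ mol⁻¹, ΔH = −33.0 kJ mol⁻¹)
    J ⇌ G, rate k4*(csat - [G]) (kL = 0.0330 min⁻¹)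
    (constants at 35 °C)

In south-west, Q and D relax towards each other by their own step, both ways together, with a half-life of 67.5 h, longer than the 20 h of the run. South-west turned 0.845 mM h⁻¹ on average, 0.655 of the crossing rate, and kept 11% of its E. Its repeat at −5 °C turned 0.148 mM h⁻¹ on average, 0.115 of the crossing rate, with G standing after 20.0 h at 0.746 mM.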